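**Retrosynthetic overview**
- The cyclobutane is the only ring to be made and is formed first: head-to-tail [2+2] photodimerisation of two molecules of crystalline (E)-3,4-dimethoxycinnamic acid 1 gives the α-truxillic diacid 2 and sets all four stereocentres at once.
- Both dihydropyridinone rings are bought intact as 5,6-dihydropyridin-2(1H)-one 3 and carried as the N-silyl lactam 4.
- The last disconnection is the two imide C–N bonds: bis(acyl fluoride) 5 (made from 2 in the flask) plus two molecules of 4 give target 6 by a new Si–F-driven, Lewis-base-catalysed N-acylation.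

Assumption: the SMILES descriptors describe the centrosymmetric α-truxillic arrangement (aryls 1,3-trans, acyls 1,3-trans, each acyl cis to one aryl neighbour and trans to the other). This molecule has an inversion centre and is achiral (meso), so "the single enantiomer" is taken to mean this one diastereomer.

**Step 1**
Reactants: 1 (E)-3,4-dimethoxycinnamic acid (two molecules)
Product: 2 (1α,2α,3β,4β)-2,4-bis(3,4-dimethoxyphenyl)cyclobutane-1,3-dicarboxylic acid
Conditions: hν (365 nm LEDs, Pyrex), finely ground crystals of the head-to-tail (α-type) polymorph (checked by powder XRD) as a stirred suspension in water, rt, 48 h; unreacted 1 removed by trituration with CH2Cl2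
Reagents that add atoms: second molecule of 1, (E)-3,4-dimethoxycinnamic acid, COc1ccc(/C=C/C(=O)O)cc1OC
Why: Topochemical (Schmidt-type) solid-state [2+2] photocycloaddition of two neighbouring molecules of 1: in the α-type crystal the E-alkenes stack antiparallel about an inversion centre with C=C contacts under about 4.2 Å, so the lattice gives only the centrosymmetric head-to-tail dimer and sets all four stereocentres together (aryl/carboxyl trans within each former alkene, cis across each new bond).

**Step 2**
Reactants: 3 5,6-dihydropyridin-2(1H)-one
Product: 4 1-(trimethylsilyl)-5,6-dihydropyridin-2(1H)-one (in equilibrium with its O-silyl lactim form)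
Conditions: Me3SiCl (1.1 equiv), Et3N (1.2 equiv), toluene, 0 °C → rt, 3 h; filter under Ar, evaporate, Kugelrohr distil
Reagents that add atoms: chlorotrimethylsilane, C[Si](C)(C)Cl
Why: Standard N-silylation of a secondary lactam N–H with Me3SiCl/Et3N; no stereocentre is involved and the tertiary amine does not add to the enone.

**Step 3**
Reactants: 2 (1α,2α,3β,4β)-2,4-bis(3,4-dimethoxyphenyl)cyclobutane-1,3-dicarboxylic acid; 4 1-(trimethylsilyl)-5,6-dihydropyridin-2(1H)-one (two molecules)
Product: 6 1,1'-{[(1α,2α,3β,4β)-2,4-bis(3,4-dimethoxyphenyl)cyclobutane-1,3-diyl]dicarbonyl}bis(5,6-dihydropyridin-2(1H)-one), via bis(acyl fluoride) 5 (not isolated)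
Conditions: (a) cyanuric fluoride (2,4,6-trifluoro-1,3,5-triazine, 1.0 equiv), pyridine (2.2 equiv), CH2Cl2, −10 °C → rt, 2 h; filter off cyanuric acid under Ar, evaporate; (b) 4 (2.4 equiv in total), 4-(dimethylamino)pyridine (DMAP, 10 mol %), MeCN, rt → 40 °C, Ar sweep
Reagents that add atoms: second molecule of 4, 1-(trimethylsilyl)-5,6-dihydropyridin-2(1H)-one, C[Si](C)(C)N1CCC=CC1=O
Why: Proposed new method: a DMAP-catalysed, Si–F-driven two-fold N-acylation of an N-silyl enelactam by an acyl fluoride (stage a is the ordinary cyanuric fluoride deoxyfluorination of a carboxylic acid); DMAP and the C(O)–F bond equilibrate with an acylpyridinium fluoride ion pair, the fluoride is pulled onto silicon of 4 (Si–F roughly 140 kcal/mol against roughly 100 for Si–N), and the resulting lactamate collapses on the acylpyridinium at N (or at O followed by a Mumm-type 1,3-O→N acyl shift, favoured by the cisoid lactim geometry), releasing DMAP and gaseous Me3SiF, so each of the two C–N bonds forms under neutral conditions without amine hydrohalide, ketene or free strong base and the four ring stereocentres from step 1 (two of them α to the acyl groups) are carried through unchanged; the closest known reaction types are the thermal N-acylation of N-trimethylsilyl lactams by acid chlorides and the aminopyridine-catalysed acylation of silyl ketene acetals and silyl ethers by acyl fluorides, whereas, as far as I know, an acyl fluoride/N-silyl lactam imide coupling has not been shown on an α,β-unsaturated lactam or twice on one cyclobutane.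

**Compound list**
1 | (E)-3,4-dimethoxycinnamic acid | COc1ccc(/C=C/C(=O)O)cc1OC | starting material
2 | (1α,2α,3β,4β)-2,4-bis(3,4-dimethoxyphenyl)cyclobutane-1,3-dicarboxylic acid (α-truxillic type, meso) | COc1ccc([C@H]2[C@H](C(=O)O)[C@H](c3ccc(OC)c(OC)c3)[C@H]2C(=O)O)cc1OC | intermediate
3 | 5,6-dihydropyridin-2(1H)-one | O=C1C=CCCN1 | starting material
4 | 1-(trimethylsilyl)-5,6-dihydropyridin-2(1H)-one | C[Si](C)(C)N1CCC=CC1=O | intermediate
5 | (1α,2α,3β,4β)-2,4-bis(3,4-dimethoxyphenyl)cyclobutane-1,3-dicarbonyl difluoride | COc1ccc([C@H]2[C@H](C(=O)F)[C@H](c3ccc(OC)c(OC)c3)[C@H]2C(=O)F)cc1OC | intermediate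
6 | 1,1'-{[(1α,2α,3β,4β)-2,4-bis(3,4-dimethoxyphenyl)cyclobutane-1,3-diyl]dicarbonyl}bis(5,6-dihydropyridin-2(1H)-one) | COc1ccc([C@H]2[C@H](C(=O)N3CCC=CC3=O)[C@H](c3ccc(OC)c(OC)c3)[C@H]2C(=O)N2CCC=CC2=O)cc1OC | target

**Step count**
Total steps: 3. Longest linear sequence: 2 (1 → 2 → 6); the lactam branch 3 → 4 is one step.

**Steps most likely to fail**

Most at risk is step 3, the new C–N coupling. The second acylation at the hindered cyclobutane carbonyl may be slow, protic residues from stage (a) may desilylate 4, and free lactamate could start aza-Michael addition to the enone; a first remedy within the method is 2 mol % n-Bu4N[Ph3SiF2] as fluoride initiator. The fallback uses known chemistry, sets out from diacid 2 (with two equivalents of lactam 3) and comes back to the route at 6. Diacid 2 is converted with (COCl)2 and catalytic DMF in CH2Cl2 into (1α,2α,3β,4β)-2,4-bis(3,4-dimethoxyphenyl)cyclobutane-1,3-dicarbonyl dichloride F1. Lactam 3 is deprotonated with LiN(SiMe3)2 in THF at −78 °C to lithium 2-oxo-5,6-dihydropyridin-1(2H)-ide F2, and F1 is added to two equivalents of it at −78 °C to give 6. This is the standard acid chloride/lithiated lactam imide formation used for this class of N-acyl dihydropyridinones.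

Second is step 1. The photodimerisation depends on having the head-to-tail polymorph and on light reaching the crystal interior, so the wrong crystal form or a product shell can give no reaction or incomplete conversion. The fallback reverses the order of C–N and cyclobutane formation; it sets out from 1 (and uses 4) and comes back at 6. Acid 1 is converted with (COCl)2 and catalytic DMF into (E)-3,4-dimethoxycinnamoyl chloride F3. Warming F3 with silyl lactam 4 in toluene (80 °C, loss of Me3SiCl) gives the monomeric imide (E)-1-[3-(3,4-dimethoxyphenyl)prop-2-enoyl]-5,6-dihydropyridin-2(1H)-one F4. Crystals of F4, screened by XRD for head-to-tail stacking, are irradiated as in step 1 so that two molecules dimerise to 6 directly; this is biomimetic and less certain than step 1 itself.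

Third is step 2. Silyl lactam 4 is moisture-sensitive and the enelactam may hydrolyse or oligomerise on distillation. The fallback drops the silyl derivative; it sets out from 3 (with 5 from stage (a) of step 3) and comes back at 6. Free lactam 3 (2.4 equiv) is acylated directly by bis(acyl fluoride) 5 with i-Pr2NEt (3 equiv) and DMAP (20 mol %) in CH2Cl2 at 40 °C, a base-mediated N–H acylation by an acyl fluoride; no new compound is made (F0).

**Further compounds**
F1 | step 3 | (1α,2α,3β,4β)-2,4-bis(3,4-dimethoxyphenyl)cyclobutane-1,3-dicarbonyl dichloride | COc1ccc([C@H]2[C@H](C(=O)Cl)[C@H](c3ccc(OC)c(OC)c3)[C@H]2C(=O)Cl)cc1OC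
F2 | step 3 | lithium 2-oxo-5,6-dihydropyridin-1(2H)-ide | [Li+].O=C1C=CCC[N-]1
F3 | step 1 | (E)-3,4-dimethoxycinnamoyl chloride | COc1ccc(/C=C/C(=O)Cl)cc1OC
F4 | step 1 | (E)-1-[3-(3,4-dimethoxyphenyl)prop-2-enoyl]-5,6-dihydropyridin-2(1H)-one | COc1ccc(/C=C/C(=O)N2CCC=CC2=O)cc1OC
F0 | step 2 | none | none
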